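If the gas is held and step 2 runs one way, the substrate in ash and oak has no lasting end but target, so I asked how fast that end is approached.

    gas phase ⇌ dissolved gas, rate k1*(csat - [dissolved gas]) (k1 = 0.45 s⁻¹, csat = 200 mM)
    substrate + dissolved gas → target (k2 = 0.47 M⁻¹ s⁻¹)
    substrate ⇌ dormant form (K3 = 2.3, k3 = 0.035 s⁻¹)
    substrate + target ⇌ idle adduct, settled at all times (K4 = 5.9 M⁻¹)

in all of them: substrate 3.0 M; gas phase 200 mM (held)

| charge | time |
|---|---|
| ash | 30 s |
| oak | 50 s |

- percent here means substrate units held: one idle adduct counts as two
- what is said of target includes idle adduct
- at the start none of the gas is dissolved
- in an amount of target, one idle adduct counts as one target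
- run time (ash): 30 s

- which of these there is most of at the end, counted by the substrate in it, ash (target / substrate)
- which of these there is most of at the end, counted by the substrate in it, oak (target / substrate)
- final amount of the leader among these, as a percentage of the substrate charged, in ash
- final amount of the leader among these, as a percentage of the substrate charged, in oak

With none dissolved, gas enters at k1 times csat, a ceiling of 90.0 mM s⁻¹. By step 2 alone, with the charge as it stood, dissolved gas has a half-life of 0.49 s, far shorter than the run, so I set inflow equal to use, a quasi-steady state. Target then forms at the ceiling times c(substrate)/(c(substrate)+c*), and c(dissolved gas) is csat times c*/(c(substrate)+c*). Here c* is k1/k2, 0.957 M, which I call the half-capture level, the unbound substrate at which target forms at half the ceiling.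

In ash, capture, my word for that share of the ceiling, began at 75.8%, because 3.0 M stood above c*. But in ash substrate and dormant form relax by step 3 alone with a half-life of 13.8 s, shorter than the run, and K4 times the starting substrate is 18, well above one, so target binds substrate strongly. I therefore put the late c(substrate) at 0.319 M, a third of c*. That gave a capture of 25.0%, a quarter. The mean of the two capture values is about half. So I committed to target leading in ash at 45.0%. Running oak on at the late capture gave 60.0%.

The forecast named target for ash and target for oak, at 65% and 71%, above my ash figure, on these grounds: “Most target is tied up as idle adduct, which holds two substrate units each”.

The flask gave target in ash at 39.3% and target in oak at 48.9%, so my figures stood 5.7 percentage points and 11 points high. Unbound substrate in ash ended at 8.78% of the charge, 0.263 M, which is below c*. Put into the half-capture relation, that reading gives c(dissolved gas) of 0.157 M, and ash held 0.154 M.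

A neighbour flask is like ash but charged with 1.2 M of substrate, and its substrate ended at 7.82% of that charge. The same relation gives 0.182 M of dissolved gas. The simulation of that neighbour flask gave 0.181 M, with target at 50.2%.

(All constants were drawn at random within sensible limits; the run is a simulation.)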